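Begin with the easy step: subtract what the protic impurity takes.

    starting material + catalyst → catalyst + target (k1 = 0.66 L mol⁻¹ s⁻¹)
    starting material → side product (k2 = 6.9 × 10⁻⁵ s⁻¹)
    starting material + protic impurity → quenched substrate (k3 = 0.045 L mol⁻¹ s⁻¹)
    target → over-reaction product (k4 = 4.4 × 10⁻⁵ s⁻¹)

- violet: starting material 1.6 M; protic impurity 0.160 M; catalyst 3.2 mM; time 6.0 h
- teal: starting material 1.6 M; protic impurity 0.160 M; catalyst 3.2 mM; time 3.0 h

- which of these there is most of at the end, counted by the starting material in it, violet (side product / over-reaction product / target / starting material)
- which of these there is most of at the end, counted by the starting material in it, teal (side product / over-reaction product / target / starting material)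
- the largest of these amounts at the end, in percent of the starting material charged, violet
- the largest of these amounts at the end, in percent of the starting material charged, teal

Both flasks hold the same charges, so reckon once. The protic impurity meets starting material on a clock of 13.9 s. The catalyst step, pseudo-first-order with catalyst regenerated, runs at 0.00211 s⁻¹, a clock of 473 s. The impurity clock is far shorter, so charge the loss at the impurity's own amount, 10.0% of the starting material. Of the remainder, the catalyst step takes a share 96.8%, being faster than the side step. Together these give the plateau, 87.2% of the charge: a bookkeeping height, not a reading.

Target decays with a half-life of 4.38 h, far longer than the catalyst clock, so let the plateau stand at time zero. Target and over-reaction product then share the plateau, and its height cancels when they are compared. Call the half-life of target the crossing time, the moment at which, with the plateau put at time zero, the two hold equal amounts in this reckoning.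

Now get the amounts two ways. First, use the exponential. Teal, read before the crossing, has target in front at 54.2%. Violet, read after it, has over-reaction product in front at 53.5%, with target at 33.7%.

Second, replace the target curve by the mean of its two ends and burn it at that level throughout. Teal ends at 53.7%, which agrees with the first way. Violet ends at 31.0%, lower by 2.7 percentage points. Find the cheat: the curve sags under its chord, so its true mean in violet, 56.3%, lies below the 59.1% that the second way used. Keep the exponential.

The forecast names over-reaction product at 52.8% for violet and target at 55.3% for teal, with “roughly 97% going to target”. Its violet figure stands below mine and its teal figure above mine.

The flask gives over-reaction product at 52.8% in violet, with target at 34.4%, and target at 55.3% in teal, with over-reaction product at 31.9%. Hold each reading time against the reckoned crossing time of 4.38 h, an estimate that puts the plateau at time zero: violet's 6.0 h lies beyond it, teal's 3.0 h lies before it, and the leader changes between them. The same flask as violet read at 4.0 h, still short of that estimate, holds target in front at 47.2% against 40.0% of over-reaction product.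

All constants were set for the occasion, and the outcome is calculated.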